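**Retrosynthetic overview**
1. The methyl ketone end of the side chain is added last, by cross-metathesis of a terminal-alkene lactone acid with 5-hexen-2-one and hydrogenation, so the ketone never meets strong base.
2. The γ-lactone (the only ring) is closed by acid from an open-chain anti-α-alkylated β-hydroxy ester, after all three stereocentres are in place.
3. Key disconnection is the C3–C4 bond, which joins two α-carbonyl (normally donor) carbons: the dianion of an (S)-β-hydroxy ester attacks ethyl L-lactate triflate, used as the α-cation (enolonium) equivalent of propanoate. Anti alkylation sets C4 and SN2 inversion sets C3.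
4. The (S)-β-hydroxy ester (C5) comes from Noyori hydrogenation of the β-keto ester made from tert-butyl acetoacetate dianion and 10-bromo-1-decene.

Assumption: the SMILES is read as the (2S,3S,4S)-oxolane acid (chain and CO2H cis, CO2H and Me trans); "C3/C4/C5" use lactone numbering (O1, C2=O, C3–Me, C4–CO2H, C5–chain); a telescoped sequence with no purified intermediate counts as one step.

**Step 1**
Reactants: 1 ethyl (S)-lactate
Product: 2 ethyl (2S)-2-{[(trifluoromethyl)sulfonyl]oxy}propanoate
Conditions: Tf2O (1.05 equiv), 2,6-lutidine (1.1 equiv), CH2Cl2, −78 → 0 °C; pentane/silica plug, used at once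
Reagents that add atoms: trifluoromethanesulfonic anhydride, O=S(=O)(OS(=O)(=O)C(F)(F)F)C(F)(F)F
Why: O-triflation of the secondary alcohol with a hindered base does not touch the C–O bond, so the (S) centre is retained and becomes a highly SN2-reactive α-carbonyl electrophile.

**Step 2**
Reactants: 3 tert-butyl acetoacetate; 4 10-bromo-1-decene
Product: 6 tert-butyl 3-oxotetradec-13-enoate, via sodium lithium dianion 5 (not isolated)
Conditions: NaH (1.1 equiv), THF, 0 °C; n-BuLi (1.05 equiv), 0 °C; 4 (0.9 equiv), 0 °C → rt; cold 1 M HCl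
Reagents that add atoms: none
Why: Huckin–Weiler dianion alkylation, in which the more basic terminal (γ) carbanion of the acetoacetate dianion is alkylated by the primary bromide (SN2); no stereocentre is formed.

**Step 3**
Reactants: 6 tert-butyl 3-oxotetradec-13-enoate
Product: 7 tert-butyl (3S)-3-hydroxytetradec-13-enoate
Conditions: [RuCl2((S)-BINAP)]2·NEt3 (0.2 mol% Ru), HCl (0.2 mol%), MeOH, H2 (3 atm), 40 °C, stopped at full ketone conversion
Reagents that add atoms: none
Why: Noyori asymmetric hydrogenation, in which the chelating β-keto ester is reduced by the (S)-BINAP–Ru hydride to the 3S carbinol (the future C5, typically ≥97% ee), while the non-chelating terminal alkene is spared at low pressure.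

**Step 4**
Reactants: 7 tert-butyl (3S)-3-hydroxytetradec-13-enoate; 2 ethyl (2S)-2-{[(trifluoromethyl)sulfonyl]oxy}propanoate
Product: 11 (2S,3S,4S)-4-methyl-5-oxo-2-(undec-10-en-1-yl)oxolane-3-carboxylic acid, via dilithium dianion 8 (not isolated), via hydroxy diester 9 (not isolated), via tert-butyl lactone ester 10 (not isolated)
Conditions: LDA (2.2 equiv, commercial solution), THF, −78 → −20 °C; then −78 °C, 2 (1.3 equiv, added quickly), 2 h; AcOH, −78 °C; work-up; crude in TFA/CH2Cl2 1:4, 0 °C → rt
Reagents that add atoms: none
Why: Proposed new method: a Fráter–Seebach alkylation whose electrophile is a secondary α-triflyloxy ester acting as a propanoate α-cation (enolonium) equivalent, so that two carbons that are both enolate carbons by natural polarity are joined; the Li-chelated Z-enolate of 8 is attacked on the face anti to the carbinol chain (anti rule, giving 4S, which is cis to the chain once the ring closes through O and the new substituent), the triflate carbon is inverted by SN2 ((S)-triflate gives 3S after the CIP priority change), and acid then closes the γ-lactone with loss of ethanol and cleaves the tert-butyl ester; the closest known chemistry is Fráter–Seebach alkylation with primary halides and the stereospecific SN2 displacement of α-triflyloxy esters by malonate and β-keto ester enolates, and the open risk is E2 or proton transfer with this more basic enolate.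

**Step 5**
Reactants: 11 (2S,3S,4S)-4-methyl-5-oxo-2-(undec-10-en-1-yl)oxolane-3-carboxylic acid; 12 5-hexen-2-one
Product: 14 (2S,3S,4S)-4-methyl-5-oxo-2-(14-oxopentadecyl)oxolane-3-carboxylic acid, via unsaturated keto acid 13 (not isolated)
Conditions: Hoveyda–Grubbs II (5 mol%), 12 (4 equiv), 1,4-benzoquinone (10 mol%), CH2Cl2, 40 °C; then EtOAc, 10% Pd/C, H2 (1 atm), rt
Reagents that add atoms: none
Why: Olefin cross-metathesis of two terminal alkenes (excess cheap partner, loss of ethene, benzoquinone suppressing double-bond migration) followed by Pd/C hydrogenation of the disubstituted alkene; ketone, lactone, acid and the three stereocentres are untouched because no base is present.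

**Compound list**
1 | ethyl (S)-lactate (ethyl (2S)-2-hydroxypropanoate) | C[C@H](O)C(=O)OCC | starting material
2 | ethyl (2S)-2-{[(trifluoromethyl)sulfonyl]oxy}propanoate | C[C@H](OS(=O)(=O)C(F)(F)F)C(=O)OCC | intermediate
3 | tert-butyl acetoacetate (tert-butyl 3-oxobutanoate) | CC(=O)CC(=O)OC(C)(C)C | starting material
4 | 10-bromo-1-decene | BrCCCCCCCCC=C | starting material
5 | sodium lithium dianion of 3 (1-tert-butoxybuta-1,3-diene-1,3-diolate) | [Na+].[Li+].C=C([O-])C=C([O-])OC(C)(C)C | intermediate
6 | tert-butyl 3-oxotetradec-13-enoate | C=CCCCCCCCCCC(=O)CC(=O)OC(C)(C)C | intermediate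
7 | tert-butyl (3S)-3-hydroxytetradec-13-enoate | C=CCCCCCCCCC[C@H](O)CC(=O)OC(C)(C)C | intermediate
8 | dilithium dianion of 7 (alkoxide and ester enolate) | [Li+].[Li+].C=CCCCCCCCCC[C@H]([O-])C=C([O-])OC(C)(C)C | intermediate
9 | 1-tert-butyl 4-ethyl (2S,3S)-2-[(1S)-1-hydroxydodec-11-en-1-yl]-3-methylbutanedioate | C=CCCCCCCCCC[C@H](O)[C@@H](C(=O)OC(C)(C)C)[C@H](C)C(=O)OCC | intermediate
10 | tert-butyl (2S,3S,4S)-4-methyl-5-oxo-2-(undec-10-en-1-yl)oxolane-3-carboxylate | C=CCCCCCCCCC[C@@H]1OC(=O)[C@@H](C)[C@@H]1C(=O)OC(C)(C)C | intermediate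
11 | (2S,3S,4S)-4-methyl-5-oxo-2-(undec-10-en-1-yl)oxolane-3-carboxylic acid | C=CCCCCCCCCC[C@@H]1OC(=O)[C@@H](C)[C@@H]1C(=O)O | intermediate
12 | 5-hexen-2-one | CC(=O)CCC=C | starting material
13 | (2S,3S,4S)-4-methyl-5-oxo-2-(14-oxopentadec-10-en-1-yl)oxolane-3-carboxylic acid (E/Z mixture) | CC(=O)CCC=CCCCCCCCCC[C@@H]1OC(=O)[C@@H](C)[C@@H]1C(=O)O | intermediate
14 | (2S,3S,4S)-4-methyl-5-oxo-2-(14-oxopentadecyl)oxolane-3-carboxylic acid | CC(=O)CCCCCCCCCCCCC[C@@H]1OC(=O)[C@@H](C)[C@@H]1C(=O)O | target

**Totals**
Total step count: 5. Longest linear sequence: 4 (steps 2, 3, 4, 5, from tert-butyl acetoacetate and 10-bromo-1-decene); step 1 is a one-step side branch.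

**Three steps most likely to fail**

Step 4 (highest risk). The dianion may act as a base toward triflate 2 (E2 to ethyl acrylate, α-deprotonation) or be O-alkylated. The fallback sets out from 7 and comes back at 11, and it changes how C3 is made. The same dianion of 7 (LDA, 2.2 equiv, THF, −78 °C) is alkylated with ethyl bromoacetate, a primary α-halo ester with no β-hydrogen, to give 1-tert-butyl 4-ethyl (2S)-2-[(1S)-1-hydroxydodec-11-en-1-yl]butanedioate F1. TFA/CH2Cl2 closes the lactone and frees the acid to give (2S,3S)-5-oxo-2-(undec-10-en-1-yl)oxolane-3-carboxylic acid F2. The carboxylate/lactone-enolate dianion of F2 (NaHMDS 2.2 equiv, THF, −78 °C) is then methylated with MeI anti to the carboxylate, which gives 11. The C3 centre is thus set by substrate-controlled enolate methylation instead of by inversion of the lactate triflate, at the cost of one step.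

Step 3. The Ru hydride may partly reduce or migrate the terminal alkene, which would later give chain-length errors in the metathesis. The fallback sets out from 6 and comes back at 7. It replaces metal-catalysed hydrogenation by a biocatalytic reduction with an (S)-selective ketoreductase from a commercial panel (NADP+, isopropanol recycling, pH 7 buffer, 30 °C), which cannot touch the alkene. No new compound is made (F0).

Step 5. Cross-metathesis on the free lactone acid may give homodimers that are hard to separate, or suffer double-bond migration. The fallback sets out from 7 and comes back at 14, and it completes the chain before the key step with the ketone masked. Compound 12 is converted (ethylene glycol, cat. TsOH, toluene, Dean–Stark) into 2-(but-3-en-1-yl)-2-methyl-1,3-dioxolane F3. Cross-metathesis of 7 with F3 (Hoveyda–Grubbs II) gives tert-butyl (3S)-3-hydroxy-16-(2-methyl-1,3-dioxolan-2-yl)hexadec-13-enoate F4, a neutral compound that is easily purified. Hydrogenation (Pd/C, H2) gives tert-butyl (3S)-3-hydroxy-16-(2-methyl-1,3-dioxolan-2-yl)hexadecanoate F5. Its dianion (LDA 2.2 equiv; the ketal is inert) is alkylated with 2 as in step 4 to give 1-tert-butyl 4-ethyl (2S,3S)-2-[(1S)-1-hydroxy-14-(2-methyl-1,3-dioxolan-2-yl)tetradecyl]-3-methylbutanedioate F6. Aqueous TFA/CH2Cl2 then lactonises, cleaves the tert-butyl ester and removes the ketal in one operation to give 14.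

**Further compounds**
F1 | step 4 | 1-tert-butyl 4-ethyl (2S)-2-[(1S)-1-hydroxydodec-11-en-1-yl]butanedioate | C=CCCCCCCCCC[C@H](O)[C@@H](C(=O)OC(C)(C)C)CC(=O)OCC
F2 | step 4 | (2S,3S)-5-oxo-2-(undec-10-en-1-yl)oxolane-3-carboxylic acid | C=CCCCCCCCCC[C@@H]1OC(=O)C[C@@H]1C(=O)O
F0 | step 3 | none | none
F3 | step 5 | 2-(but-3-en-1-yl)-2-methyl-1,3-dioxolane | C=CCCC1(C)OCCO1
F4 | step 5 | tert-butyl (3S)-3-hydroxy-16-(2-methyl-1,3-dioxolan-2-yl)hexadec-13-enoate | CC1(OCCO1)CCC=CCCCCCCCCC[C@H](O)CC(=O)OC(C)(C)C
F5 | step 5 | tert-butyl (3S)-3-hydroxy-16-(2-methyl-1,3-dioxolan-2-yl)hexadecanoate | CC1(OCCO1)CCCCCCCCCCCCC[C@H](O)CC(=O)OC(C)(C)C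
F6 | step 5 | 1-tert-butyl 4-ethyl (2S,3S)-2-[(1S)-1-hydroxy-14-(2-methyl-1,3-dioxolan-2-yl)tetradecyl]-3-methylbutanedioate | CC1(OCCO1)CCCCCCCCCCCCC[C@H](O)[C@@H](C(=O)OC(C)(C)C)[C@H](C)C(=O)OCC
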